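Numbering: ring A = C1–C5, C10 (exocyclic methylene on C4); ring B = C5–C10 (C8 methyl, C9 quaternary). Everything rests on closing ring B last, at the bond between the quaternary ring-fusion carbon C5 and the methylene C6. The step exploits that C5 is α to C4, whose methylene is a masked ketone: a 2-methylcyclohex-2-enone (ring A) bearing on C10 the preassembled chain C9–C8–C7–C6–OTs, built on (S)-4-methyl-δ-valerolactone, gives its extended dienolate, which alkylates at C5. One operation forms ring B and quaternary C5; C10 stays trigonal, so the trans fusion is set afterwards by radical hydrogenation, before C4 methylenation and arene carboxylation.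

Key step: step 13

Assumption: compounds 1, 7 and 16 are taken as commercial; hydroxy ketone 21 is drawn in its open form and may sit partly as the cyclic hemiketal (the protonated form of 20), which reacts alike in step 11.

Step 1
Reactants: 1 methyl hydrogen (R)-3-methylglutarate
Product: 3 (S)-4-methyltetrahydro-2H-pyran-2-one, via hydroxy acid 2 (not isolated)
Conditions: LiH, THF, 0 °C; LiBH4, 45 °C; then 3 M HCl, rt
Reagents that add atoms: none
Why: LiBH4 reduces the methyl ester but not the lithium carboxylate and acid then lactonises the hydroxy acid, so the untouched stereocentre of 1 ends as the (S)-centre of 3, the later C8 (chemoselective ester reduction and lactonisation).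

Step 2
Reactants: 3 (S)-4-methyltetrahydro-2H-pyran-2-one
Product: 5 (3S,4S)-3-(hydroxymethyl)-4-methyltetrahydro-2H-pyran-2-one, via lithium enolate 4 (not isolated)
Conditions: lithium diisopropylamide (LDA), THF, −78 °C; CH2O (gas), −78 → −20 °C; aq. NH4Cl
Reagents that add atoms: formaldehyde, C=O
Why: Aldol addition of the lactone enolate to monomeric formaldehyde should occur anti to the neighbouring methyl group (trans product); this centre is planarised again in step 7, so its configuration here is not critical.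

Step 3
Reactants: 5 (3S,4S)-3-(hydroxymethyl)-4-methyltetrahydro-2H-pyran-2-one
Product: 6 (3S,4S)-3-[(methoxymethoxy)methyl]-4-methyltetrahydro-2H-pyran-2-one
Conditions: MOMCl, i-Pr2NEt, CH2Cl2, 0 °C → rt
Reagents that add atoms: chloromethyl methyl ether (MOMCl), COCCl
Why: Standard methoxymethylation of a primary alcohol under mild base, which touches no stereocentre and gives a group stable to all later basic and organometallic steps.

Step 4
Reactants: 7 2-methoxybenzene-1,3-diol
Product: 8 2-methoxy-1,3-bis(methoxymethoxy)benzene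
Conditions: MOMCl, i-Pr2NEt, CH2Cl2, 0 °C → rt
Reagents that add atoms: chloromethyl methyl ether (MOMCl), COCCl
Why: Double O-alkylation of the phenols gives MOM ethers that later serve as ortho-directing groups.

Step 5
Reactants: 8 2-methoxy-1,3-bis(methoxymethoxy)benzene
Product: 11 [3-methoxy-2,4-bis(methoxymethoxy)phenyl]methanol, via aryllithium 9 (not isolated), via aldehyde 10 (not isolated)
Conditions: n-BuLi, TMEDA, THF, 0 °C; DMF, −78 °C → rt; then MeOH, NaBH4, 0 °C
Reagents that add atoms: N,N-dimethylformamide, CN(C)C=O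
Why: Directed ortho-metalation places lithium next to a methoxymethoxy group (the two such positions are equivalent), DMF formylates the aryllithium and borohydride reduces the aldehyde in the same flask.

Step 6
Reactants: 11 [3-methoxy-2,4-bis(methoxymethoxy)phenyl]methanol
Product: 13 1-(bromomethyl)-3-methoxy-2,4-bis(methoxymethoxy)benzene, via mesylate 12 (not isolated)
Conditions: MsCl, Et3N, CH2Cl2, −20 °C; then LiBr, THF, 0 °C; used at once
Reagents that add atoms: lithium bromide, [Li+].[Br-]
Why: Mesylation followed by Finkelstein-type displacement gives the benzylic bromide without acid, so the MOM ethers survive.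

Step 7
Reactants: 6 (3S,4S)-3-[(methoxymethoxy)methyl]-4-methyltetrahydro-2H-pyran-2-one; 13 1-(bromomethyl)-3-methoxy-2,4-bis(methoxymethoxy)benzene
Product: 15 (3R,4S)-3-[3-methoxy-2,4-bis(methoxymethoxy)benzyl]-3-[(methoxymethoxy)methyl]-4-methyltetrahydro-2H-pyran-2-one, via lithium enolate 14 (not isolated)
Conditions: LDA, THF, DMPU, −78 °C; then 13, −78 → −40 °C
Reagents that add atoms: none
Why: The tetrasubstituted lactone enolate should be alkylated on the face anti to the adjacent methyl group, so the benzyl group ends trans and the CH2OMOM arm cis to that methyl, which sets quaternary C9 relative to C8 (diastereoselective enolate alkylation; the low temperature holds back β-elimination of the alkoxide).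

Step 8
Reactants: 16 4-chlorobutanoyl chloride
Product: 17 6-chlorohexan-3-one
Conditions: EtMgBr, Fe(acac)3 (cat.), THF, −78 °C
Reagents that add atoms: ethylmagnesium bromide, CC[Mg]Br
Why: Iron-catalysed acylation of the Grignard reagent by the acid chloride is much faster than attack on the ketone formed or on the alkyl chloride.

Step 9
Reactants: 17 6-chlorohexan-3-one
Product: 18 2-(3-chloropropyl)-2-ethyl-1,3-dioxolane
Conditions: ethylene glycol, p-TsOH (cat.), toluene, reflux, Dean–Stark
Reagents that add atoms: ethylene glycol, OCCO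
Why: Acid-catalysed ketalisation with azeotropic removal of water masks the ketone for the organolithium step.

Step 10
Reactants: 18 2-(3-chloropropyl)-2-ethyl-1,3-dioxolane; 15 (3R,4S)-3-[3-methoxy-2,4-bis(methoxymethoxy)benzyl]-3-[(methoxymethoxy)methyl]-4-methyltetrahydro-2H-pyran-2-one
Product: 21 (5R,6S)-1-(2-ethyl-1,3-dioxolan-2-yl)-8-hydroxy-5-[3-methoxy-2,4-bis(methoxymethoxy)benzyl]-5-[(methoxymethoxy)methyl]-6-methyloctan-4-one, via organolithium 19 (not isolated), via lithium hemiketal alkoxide 20 (not isolated)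
Conditions: Li, 4,4′-di-tert-butylbiphenyl (cat.), THF, −78 °C; then 15, −78 °C; aq. NH4Cl
Reagents that add atoms: none
Why: Reductive lithiation of the primary chloride gives an organolithium that should add only once to the lactone, because the tetrahedral lithium hemiketal alkoxide next to the quaternary carbon persists until the quench (acyl substitution of a lactone to a δ-hydroxy ketone); C9 has no α-hydrogen and cannot epimerise.

Step 11
Reactants: 21 (5R,6S)-1-(2-ethyl-1,3-dioxolan-2-yl)-8-hydroxy-5-[3-methoxy-2,4-bis(methoxymethoxy)benzyl]-5-[(methoxymethoxy)methyl]-6-methyloctan-4-one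
Product: 23 3-{(2S,3S)-5-hydroxy-1-[3-methoxy-2,4-bis(methoxymethoxy)phenyl]-2-[(methoxymethoxy)methyl]-3-methylpentan-2-yl}-2-methylcyclohex-2-en-1-one, via diketone 22 (not isolated)
Conditions: PPTS, acetone/H2O, 40 °C; concentrate; then KOH, MeOH, 65 °C
Reagents that add atoms: water, O
Why: The dialkyl ketal hydrolyses far faster than the formaldehyde acetals, and the 1,5-diketone can only close by attack of C5 on the C10 carbonyl, which after dehydration gives ring A as the 2-methylcyclohex-2-enone (intramolecular aldol condensation); any β,γ-isomer would give the same dienolate in step 13.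

Step 12
Reactants: 23 3-{(2S,3S)-5-hydroxy-1-[3-methoxy-2,4-bis(methoxymethoxy)phenyl]-2-[(methoxymethoxy)methyl]-3-methylpentan-2-yl}-2-methylcyclohex-2-en-1-one
Product: 24 (3S,4S)-4-[(methoxymethoxy)methyl]-5-[3-methoxy-2,4-bis(methoxymethoxy)phenyl]-3-methyl-4-(2-methyl-3-oxocyclohex-1-en-1-yl)pentyl 4-methylbenzenesulfonate
Conditions: TsCl, pyridine, DMAP (cat.), CH2Cl2, 0 °C
Reagents that add atoms: p-toluenesulfonyl chloride, Cc1ccc(cc1)S(Cl)(=O)=O
Why: Sulfonylation of the only free hydroxyl, a primary one, turns C6 into the electrophile for ring closure.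

Step 13
Reactants: 24 (3S,4S)-4-[(methoxymethoxy)methyl]-5-[3-methoxy-2,4-bis(methoxymethoxy)phenyl]-3-methyl-4-(2-methyl-3-oxocyclohex-1-en-1-yl)pentyl 4-methylbenzenesulfonate
Product: 26 (5S,6S,8aS)-5-[3-methoxy-2,4-bis(methoxymethoxy)benzyl]-5-[(methoxymethoxy)methyl]-6,8a-dimethyl-3,5,6,7,8,8a-hexahydronaphthalen-1(2H)-one, via potassium dienolate 25 (not isolated)
Conditions: KOt-Bu, THF (high dilution), −20 °C → rt
Reagents that add atoms: none
Why: Potassium tert-butoxide equilibrates the enone to the extended dienolate O–C4=C5(CH3)–C10=C1, whose α-carbon C5 displaces the primary tosylate at C6 by SN2; the closest known reaction type is the intramolecular deconjugative α-alkylation of α,β-unsaturated ketones, which gives bicyclic β,γ-unsaturated ketones with an angular methyl group. Ring B (C5–C6–C7–C8–C9–C10) closes in the 6-(enolexo)-exo-tet mode with trigonal C10 inside the new ring. The only new stereocentre, quaternary C5, is controlled by C8 and C9 through a chair-like transition state in which the C8 methyl is equatorial and the large benzyl arm lies in the dienolate plane away from the C5 methyl, so the small CH2OMOM arm is axial and C6 attacks the opposite face of C5, which should leave the C5 methyl cis to CH2OMOM and to the C8 methyl as required. The step needs C5 (α) over C1 (γ) and over oxygen: α-attack is the kinetic rule for such dienolates, it alone relieves the eclipsing strain between the C5 methyl and quaternary C9 on neighbouring trigonal carbons, γ-closure would push a C9 arm against that methyl, and O-alkylation would need an eight-membered ring. C10 is deliberately left trigonal, because closure onto C5 next to a tetrahedral C10–H would force the cis ring fusion; its configuration is set in step 14.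

Step 14
Reactants: 26 (5S,6S,8aS)-5-[3-methoxy-2,4-bis(methoxymethoxy)benzyl]-5-[(methoxymethoxy)methyl]-6,8a-dimethyl-3,5,6,7,8,8a-hexahydronaphthalen-1(2H)-one
Product: 27 (4aS,5S,6S,8aS)-5-[3-methoxy-2,4-bis(methoxymethoxy)benzyl]-5-[(methoxymethoxy)methyl]-6,8a-dimethyloctahydronaphthalen-1(2H)-one
Conditions: Mn(dpm)3 (cat., dpm = dipivaloylmethanate), PhSiH3, t-BuOOH, i-PrOH, rt
Reagents that add atoms: none
Why: Hydrogen-atom transfer from a manganese hydride to C1 gives the tertiary C10 radical, which should take its hydrogen on the face away from the axial C5 methyl and the axial CH2OMOM arm and so give the trans-fused chair–chair decalin, setting C10 (radical hydrogen-atom-transfer hydrogenation with thermodynamic-type stereocontrol).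

Step 15
Reactants: 27 (4aS,5S,6S,8aS)-5-[3-methoxy-2,4-bis(methoxymethoxy)benzyl]-5-[(methoxymethoxy)methyl]-6,8a-dimethyloctahydronaphthalen-1(2H)-one
Product: 28 (1S,2S,4aS,8aR)-1-[3-methoxy-2,4-bis(methoxymethoxy)benzyl]-1-[(methoxymethoxy)methyl]-2,4a-dimethyl-5-methylidenedecahydronaphthalene
Conditions: Ph3PCH3Br, KOt-Bu, toluene, 100 °C
Reagents that add atoms: methyltriphenylphosphonium bromide, C[P+](c1ccccc1)(c1ccccc1)c1ccccc1.[Br-]
Why: Wittig methylenation of the hindered C4 ketone next to quaternary C5 needs excess ylide and heat, and no stereocentre is at risk because C5 carries no hydrogen and C3 is a methylene.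

Step 16
Reactants: 28 (1S,2S,4aS,8aR)-1-[3-methoxy-2,4-bis(methoxymethoxy)benzyl]-1-[(methoxymethoxy)methyl]-2,4a-dimethyl-5-methylidenedecahydronaphthalene
Product: 30 methyl 3-methoxy-2,4-bis(methoxymethoxy)-5-{[(1S,2S,4aS,8aR)-1-[(methoxymethoxy)methyl]-2,4a-dimethyl-5-methylidenedecahydronaphthalen-1-yl]methyl}benzoate, via aryllithium 29 (not isolated)
Conditions: s-BuLi, TMEDA, THF, −78 °C; then ClCO2Me, −78 °C
Reagents that add atoms: methyl chloroformate, COC(=O)Cl
Why: Directed ortho-metalation occurs at the only ring position that has both a free hydrogen and a neighbouring methoxymethoxy group, and the aryllithium is acylated by the chloroformate; the ester is brought in only now because it would not survive steps 10 and 15.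

Step 17
Reactants: 30 methyl 3-methoxy-2,4-bis(methoxymethoxy)-5-{[(1S,2S,4aS,8aR)-1-[(methoxymethoxy)methyl]-2,4a-dimethyl-5-methylidenedecahydronaphthalen-1-yl]methyl}benzoate
Product: 31 methyl 2,4-dihydroxy-5-{[(1S,2S,4aS,8aR)-1-(hydroxymethyl)-2,4a-dimethyl-5-methylidenedecahydronaphthalen-1-yl]methyl}-3-methoxybenzoate
Conditions: ZnBr2, n-PrSH, CH2Cl2, 0 °C → rt
Reagents that add atoms: none
Why: Zinc bromide activates the three MOM acetals and the thiol captures the methoxymethyl cation, so all three fall together without a protic acid that could protonate the 1,1-disubstituted alkene (Lewis acid–thiol acetal cleavage).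

Compound list

1 | methyl hydrogen (R)-3-methylglutarate [(R)-5-methoxy-3-methyl-5-oxopentanoic acid] | COC(=O)C[C@H](C)CC(=O)O | starting material
2 | (S)-5-hydroxy-3-methylpentanoic acid | OCC[C@H](C)CC(=O)O | intermediate
3 | (S)-4-methyltetrahydro-2H-pyran-2-one | O=C1C[C@@H](C)CCO1 | intermediate
4 | lithium enolate of 3 | [Li+].[O-]C1=C[C@@H](C)CCO1 | intermediate
5 | (3S,4S)-3-(hydroxymethyl)-4-methyltetrahydro-2H-pyran-2-one (trans) | O=C1[C@H](CO)[C@@H](C)CCO1 | intermediate
6 | (3S,4S)-3-[(methoxymethoxy)methyl]-4-methyltetrahydro-2H-pyran-2-one | O=C1[C@H](COCOC)[C@@H](C)CCO1 | intermediate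
7 | 2-methoxybenzene-1,3-diol | COc1c(O)cccc1O | starting material
8 | 2-methoxy-1,3-bis(methoxymethoxy)benzene | COCOc1cccc(OCOC)c1OC | intermediate
9 | [3-methoxy-2,4-bis(methoxymethoxy)phenyl]lithium | [Li]c1ccc(OCOC)c(OC)c1OCOC | intermediate
10 | 3-methoxy-2,4-bis(methoxymethoxy)benzaldehyde | O=Cc1ccc(OCOC)c(OC)c1OCOC | intermediate
11 | [3-methoxy-2,4-bis(methoxymethoxy)phenyl]methanol | OCc1ccc(OCOC)c(OC)c1OCOC | intermediate
12 | 3-methoxy-2,4-bis(methoxymethoxy)benzyl methanesulfonate | CS(=O)(=O)OCc1ccc(OCOC)c(OC)c1OCOC | intermediate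
13 | 1-(bromomethyl)-3-methoxy-2,4-bis(methoxymethoxy)benzene | BrCc1ccc(OCOC)c(OC)c1OCOC | intermediate
14 | lithium enolate of 6 | [Li+].[O-]C1=C(COCOC)[C@@H](C)CCO1 | intermediate
15 | (3R,4S)-3-[3-methoxy-2,4-bis(methoxymethoxy)benzyl]-3-[(methoxymethoxy)methyl]-4-methyltetrahydro-2H-pyran-2-one (benzyl trans, CH2OMOM cis to the 4-methyl) | O=C1[C@](COCOC)(Cc2ccc(OCOC)c(OC)c2OCOC)[C@@H](C)CCO1 | intermediate
16 | 4-chlorobutanoyl chloride | O=C(Cl)CCCCl | starting material
17 | 6-chlorohexan-3-one | CCC(=O)CCCCl | intermediate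
18 | 2-(3-chloropropyl)-2-ethyl-1,3-dioxolane | CCC1(CCCCl)OCCO1 | intermediate
19 | [3-(2-ethyl-1,3-dioxolan-2-yl)propyl]lithium | [Li]CCCC1(CC)OCCO1 | intermediate
20 | lithium (3R,4S)-2-[3-(2-ethyl-1,3-dioxolan-2-yl)propyl]-3-[3-methoxy-2,4-bis(methoxymethoxy)benzyl]-3-[(methoxymethoxy)methyl]-4-methyltetrahydro-2H-pyran-2-olate (either configuration at C2) | [Li+].[O-]C1(CCCC2(CC)OCCO2)[C@](COCOC)(Cc2ccc(OCOC)c(OC)c2OCOC)[C@@H](C)CCO1 | intermediate
21 | (5R,6S)-1-(2-ethyl-1,3-dioxolan-2-yl)-8-hydroxy-5-[3-methoxy-2,4-bis(methoxymethoxy)benzyl]-5-[(methoxymethoxy)methyl]-6-methyloctan-4-one | CCC1(CCCC(=O)[C@](COCOC)(Cc2ccc(OCOC)c(OC)c2OCOC)[C@@H](C)CCO)OCCO1 | intermediate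
22 | (8R,9S)-11-hydroxy-8-[3-methoxy-2,4-bis(methoxymethoxy)benzyl]-8-[(methoxymethoxy)methyl]-9-methylundecane-3,7-dione | CCC(=O)CCCC(=O)[C@](COCOC)(Cc1ccc(OCOC)c(OC)c1OCOC)[C@@H](C)CCO | intermediate
23 | 3-{(2S,3S)-5-hydroxy-1-[3-methoxy-2,4-bis(methoxymethoxy)phenyl]-2-[(methoxymethoxy)methyl]-3-methylpentan-2-yl}-2-methylcyclohex-2-en-1-one | CC1=C(CCCC1=O)[C@](COCOC)(Cc2ccc(OCOC)c(OC)c2OCOC)[C@@H](C)CCO | intermediate
24 | (3S,4S)-4-[(methoxymethoxy)methyl]-5-[3-methoxy-2,4-bis(methoxymethoxy)phenyl]-3-methyl-4-(2-methyl-3-oxocyclohex-1-en-1-yl)pentyl 4-methylbenzenesulfonate | CC1=C(CCCC1=O)[C@](COCOC)(Cc2ccc(OCOC)c(OC)c2OCOC)[C@@H](C)CCOS(=O)(=O)c3ccc(C)cc3 | intermediate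
25 | potassium dienolate of 24 (O–C4=C5–C10=C1) | [K+].[O-]C1=C(C)C(=CCC1)[C@](COCOC)(Cc2ccc(OCOC)c(OC)c2OCOC)[C@@H](C)CCOS(=O)(=O)c3ccc(C)cc3 | intermediate
26 | (5S,6S,8aS)-5-[3-methoxy-2,4-bis(methoxymethoxy)benzyl]-5-[(methoxymethoxy)methyl]-6,8a-dimethyl-3,5,6,7,8,8a-hexahydronaphthalen-1(2H)-one | O=C1CCC=C2[C@](COCOC)(Cc3ccc(OCOC)c(OC)c3OCOC)[C@@H](C)CC[C@]12C | intermediate
27 | (4aS,5S,6S,8aS)-5-[3-methoxy-2,4-bis(methoxymethoxy)benzyl]-5-[(methoxymethoxy)methyl]-6,8a-dimethyloctahydronaphthalen-1(2H)-one (trans-fused) | O=C1CCC[C@H]2[C@](COCOC)(Cc3ccc(OCOC)c(OC)c3OCOC)[C@@H](C)CC[C@]12C | intermediate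
28 | (1S,2S,4aS,8aR)-1-[3-methoxy-2,4-bis(methoxymethoxy)benzyl]-1-[(methoxymethoxy)methyl]-2,4a-dimethyl-5-methylidenedecahydronaphthalene | C=C1CCC[C@H]2[C@](COCOC)(Cc3ccc(OCOC)c(OC)c3OCOC)[C@@H](C)CC[C@]12C | intermediate
29 | aryllithium of 28 (lithium ortho to the 4-methoxymethoxy group) | C=C1CCC[C@H]2[C@](COCOC)(Cc3cc([Li])c(OCOC)c(OC)c3OCOC)[C@@H](C)CC[C@]12C | intermediate
30 | methyl 3-methoxy-2,4-bis(methoxymethoxy)-5-{[(1S,2S,4aS,8aR)-1-[(methoxymethoxy)methyl]-2,4a-dimethyl-5-methylidenedecahydronaphthalen-1-yl]methyl}benzoate | C=C1CCC[C@H]2[C@](COCOC)(Cc3cc(C(=O)OC)c(OCOC)c(OC)c3OCOC)[C@@H](C)CC[C@]12C | intermediate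
31 | methyl 2,4-dihydroxy-5-{[(1S,2S,4aS,8aR)-1-(hydroxymethyl)-2,4a-dimethyl-5-methylidenedecahydronaphthalen-1-yl]methyl}-3-methoxybenzoate | C=C1CCC[C@H]2[C@](CO)(Cc3cc(C(=O)OC)c(O)c(OC)c3O)[C@@H](C)CC[C@]12C | target

Total step count: 17. Longest linear sequence: 12 steps (1, 2, 3, 7, 10, 11, 12, 13, 14, 15, 16, 17); steps 4–6 and 8–9 are side branches.

Steps most likely to fail

Step 13 (key step). The ambident dienolate may close through its γ-carbon C1 instead of C5, base-induced elimination of the tosylate may outrun enolisation, and the face discrimination at C5 rests on modest conformational preferences. The fallback replaces the potassium dienolate by a metalated hydrazone, a nucleophile class known to alkylate unsaturated ketone derivatives at the α-carbon. It sets out from alcohol 23: condensation with N,N-dimethylhydrazine should give the dimethylhydrazone of 23 F1, tosylation the hydrazone tosylate F2, and LDA in THF the lithiated aza-dienolate, whose ring closure at C5 gives the bicyclic hydrazone F3. Hydrolysis with Cu(OAc)2 in aqueous THF then releases ketone 26, where the route is rejoined.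

Step 14. The C10 radical lies β to the C4 carbonyl and may undergo 1,2-acyl migration before it is reduced, and hydrogen delivery at this very crowded centre may lose its face preference. The fallback takes the carbonyl out of play for the radical step. It sets out from 26: NaBH4 in MeOH should reduce the ketone, from the face away from the angular methyl, to the homoallylic alcohol F4. The same hydrogen-atom-transfer hydrogenation, now without a carbonyl flanking the radical, should give the trans-fused alcohol F5, and Dess–Martin oxidation returns ketone 27.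

Step 11. Aldol addition to the C10 carbonyl, buried next to quaternary C9, may be too slow or may revert before dehydration. The fallback closes ring A by an irreversible olefination instead. It sets out from lactone 15: vinyllithium at −78 °C should give the hydroxy vinyl ketone F6. The dianion of dimethyl (3-oxobutan-2-yl)phosphonate (NaH, then n-BuLi) then adds through its terminal carbon in conjugate fashion to give the keto phosphonate F7. NaH in THF closes the ring by intramolecular Horner–Wadsworth–Emmons olefination onto the C10 ketone and delivers enone 23.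

Further compounds

F1 | step 13 | N,N-dimethylhydrazone of enone alcohol 23 | CN(C)N=C1CCCC(=C1C)[C@](COCOC)(Cc2ccc(OCOC)c(OC)c2OCOC)[C@@H](C)CCO
F2 | step 13 | 4-methylbenzenesulfonate of F1 | CN(C)N=C1CCCC(=C1C)[C@](COCOC)(Cc2ccc(OCOC)c(OC)c2OCOC)[C@@H](C)CCOS(=O)(=O)c3ccc(C)cc3
F3 | step 13 | N,N-dimethylhydrazone of bicyclic ketone 26 | CN(C)N=C1CCC=C2[C@](COCOC)(Cc3ccc(OCOC)c(OC)c3OCOC)[C@@H](C)CC[C@]12C
F4 | step 14 | C4 alcohol of 26 (hydroxyl cis to the angular methyl, C1=C10 alkene retained) | O[C@H]1CCC=C2[C@](COCOC)(Cc3ccc(OCOC)c(OC)c3OCOC)[C@@H](C)CC[C@]12C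
F5 | step 14 | trans-fused C4 alcohol of 27 (hydroxyl cis to the angular methyl) | O[C@H]1CCC[C@H]2[C@](COCOC)(Cc3ccc(OCOC)c(OC)c3OCOC)[C@@H](C)CC[C@]12C
F6 | step 11 | (4R,5S)-7-hydroxy-4-[3-methoxy-2,4-bis(methoxymethoxy)benzyl]-4-[(methoxymethoxy)methyl]-5-methylhept-1-en-3-one | C=CC(=O)[C@](COCOC)(Cc1ccc(OCOC)c(OC)c1OCOC)[C@@H](C)CCO
F7 | step 11 | dimethyl [(8R,9S)-11-hydroxy-8-[3-methoxy-2,4-bis(methoxymethoxy)benzyl]-8-[(methoxymethoxy)methyl]-9-methyl-3,7-dioxoundecan-2-yl]phosphonate (both epimers at the phosphonate carbon) | COP(=O)(OC)C(C)C(=O)CCCC(=O)[C@](COCOC)(Cc1ccc(OCOC)c(OC)c1OCOC)[C@@H](C)CCO
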